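**Retrosynthetic overview**
- Target ⇐ its diethyl ester (saponification last) ⇐ Wittig reaction of a C24 aldehyde with an α-(4-methylpent-3-enyl) ester ylide (E-enoate).
- C24 aldehyde ⇐ vinyl-ether Claisen rearrangement of an isopropenyl carbinol (E trisubstituted alkene) ⇐ Z-selective Ando olefination of 3-(furan-3-yl)propanal with a phosphonate made by C-alkylation with a primary iodide.
- Key disconnection is a C–O bond: the chiral core, (3R)-5-oxo-3-(prop-1-en-2-yl)pentyl acetate ⇐ (R)-limonene by ozonolysis of the ring alkene and Criegee rearrangement (carbon-to-oxygen shift). The stereocentre is bought with limonene.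
- Rings: none is formed. The limonene ring is opened in step 1 and the furan is bought as 3-bromofuran.

Assumption: (R)-(+)-limonene of ≥ 98% ee is used; the carbinol centre made in step 2 is carried as an epimer mixture (RS) because step 7 removes it.

**Route**

Step 1
Reactants: 1 (R)-(+)-limonene, (4R)-1-methyl-4-(prop-1-en-2-yl)cyclohex-1-ene
Product: 4 (3R)-5-oxo-3-(prop-1-en-2-yl)pentyl acetate, via methoxy hydroperoxide 2 (not isolated), via peroxyacetate 3 (not isolated)
Conditions: O3 (1.0 equiv, Sudan Red 7B end point), CH2Cl2/MeOH 5:1, NaHCO3, −78 °C; N2 purge, concentrate cold; then Ac2O, Et3N, DMAP (5 mol%), CH2Cl2, 0 → 23 °C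
Reagents that add atoms: ozone, [O-][O+]=O
Why: Proposed new method: ozonolysis in methanol followed by acylation-triggered Criegee rearrangement, established for 1,1-disubstituted alkenes (isopropenyl to acetate, methylenecycloalkane to lactone), is applied here to the ring alkene of a terpene diene; ozone attacks the trisubstituted C1=C2 bond much faster than the isopropenyl group, the primary ozonide is expected to open mainly (about 2–3:1) to the C2 aldehyde and the more substituted C1 carbonyl oxide, methanol traps this as 2, O-acetylation gives 3, and C6 migrates from C1 to oxygen with loss of acetate, so that C1 and C7 end as the acetyl group of a primary acetate (new C6–O bond) while C4 is untouched and stays R; the closest known reaction is the Baeyer–Villiger-type Criegee rearrangement of α-alkoxy hydroperoxides.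

Step 2
Reactants: 4 (3R)-5-oxo-3-(prop-1-en-2-yl)pentyl acetate
Product: 6 (3RS,5R)-2-methyl-5-(prop-1-en-2-yl)hept-1-ene-3,7-diol, via hydroxy acetate 5 (not isolated)
Conditions: CH2=C(CH3)MgBr (1.15 equiv), THF, −78 °C; then MeOH, K2CO3 (0.3 equiv), 23 °C
Reagents that add atoms: isopropenylmagnesium bromide, C=C(C)[Mg]Br
Why: Grignard 1,2-addition is far faster at the aldehyde than at the acetate at −78 °C, and the acetate is then removed by K2CO3-catalysed transesterification in the same flask; the new carbinol centre forms unselectively and is erased in step 7.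

Step 3
Reactants: 6 (3RS,5R)-2-methyl-5-(prop-1-en-2-yl)hept-1-ene-3,7-diol
Product: 7 (3RS,5S)-7-iodo-2-methyl-5-(prop-1-en-2-yl)hept-1-en-3-ol
Conditions: PPh3 (1.15 equiv), I2 (1.15 equiv), imidazole, CH2Cl2, 0 °C
Reagents that add atoms: iodine, II
Why: Appel (Garegg) iodination, in which the unhindered primary alkoxyphosphonium ion forms and is displaced by iodide faster than the secondary allylic one; the stereocentre is untouched and its label becomes S only because iodine raises the CIP priority of that arm.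

Step 4
Reactants: 7 (3RS,5S)-7-iodo-2-methyl-5-(prop-1-en-2-yl)hept-1-en-3-ol; 8 ethyl 2-[bis(2-methylphenoxy)phosphoryl]acetate
Product: 9 ethyl (2RS,5R,7RS)-2-[bis(2-methylphenoxy)phosphoryl]-7-hydroxy-8-methyl-5-(prop-1-en-2-yl)non-8-enoate
Conditions: 8 (1.3 equiv), NaH (1.25 equiv), DMF, 0 °C; then 7, 23 → 40 °C
Reagents that add atoms: none
Why: SN2 C-alkylation of the stabilised phosphonoacetate anion by a primary iodide; the anion is far too weak a base to deprotonate the free alcohol, so no cyclic ether forms.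

Step 5
Reactants: 10 3-bromofuran; 11 prop-2-en-1-ol (allyl alcohol)
Product: 12 3-(furan-3-yl)propanal
Conditions: Pd(OAc)2 (3 mol%), Bu4NCl, NaHCO3, DMF, 70 °C
Reagents that add atoms: none
Why: Heck arylation of allyl alcohol under Jeffery conditions, where the furyl–palladium species adds to the terminal carbon and β-hydride elimination toward the carbinol gives the enol and hence the saturated aldehyde.

Step 6
Reactants: 9 ethyl (2RS,5R,7RS)-2-[bis(2-methylphenoxy)phosphoryl]-7-hydroxy-8-methyl-5-(prop-1-en-2-yl)non-8-enoate; 12 3-(furan-3-yl)propanal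
Product: 13 ethyl (2Z,5R,7RS)-2-[3-(furan-3-yl)propylidene]-7-hydroxy-8-methyl-5-(prop-1-en-2-yl)non-8-enoate
Conditions: NaH (1.05 equiv), THF, 0 °C; then 12 (1.2 equiv), −78 → 0 °C
Reagents that add atoms: none
Why: Ando variant of the Horner–Wadsworth–Emmons olefination, in which the electron-poor diaryl phosphonate eliminates from the kinetically formed adduct before it equilibrates and so places the ester cis to the new alkyl chain (Z, typically ≥ 95:5 for α-alkyl reagents and aliphatic aldehydes).

Step 7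
Reactants: 13 ethyl (2Z,5R,7RS)-2-[3-(furan-3-yl)propylidene]-7-hydroxy-8-methyl-5-(prop-1-en-2-yl)non-8-enoate
Product: 15 ethyl (2Z,5R,7E)-2-[3-(furan-3-yl)propylidene]-8-methyl-11-oxo-5-(prop-1-en-2-yl)undec-7-enoate, via allyl vinyl ether 14 (not isolated)
Conditions: butyl vinyl ether (solvent), Pd(OCOCF3)2 (2 mol%), 4,7-diphenyl-1,10-phenanthroline (2 mol%), Et3N (10 mol%), 75 °C; evaporate; toluene, 135 °C (sealed)
Reagents that add atoms: butyl vinyl ether, C=COCCCC
Why: vinyl ether exchange catalysed by divalent palladium gives 14, whose Claisen rearrangement runs through a chair transition state with the C6 chain equatorial and so gives the E trisubstituted alkene (typically > 95:5) and the aldehyde from both carbinol epimers.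

Step 8
Reactants: 16 ethyl 2-(triphenyl-λ5-phosphanylidene)acetate; 17 5-bromo-2-methylpent-2-ene
Product: 19 ethyl 6-methyl-2-(triphenyl-λ5-phosphanylidene)hept-5-enoate, via phosphonium bromide 18 (not isolated)
Conditions: 16 (2.1 equiv), toluene, 105 °C, 48 h; filter off the salt
Reagents that add atoms: none
Why: C-alkylation of the ester-stabilised ylide by the primary bromide gives salt 18, which the second equivalent of 16 deprotonates (transylidation); the ylide is too weak a base to eliminate HBr from 17.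

Step 9
Reactants: 15 ethyl (2Z,5R,7E)-2-[3-(furan-3-yl)propylidene]-8-methyl-11-oxo-5-(prop-1-en-2-yl)undec-7-enoate; 19 ethyl 6-methyl-2-(triphenyl-λ5-phosphanylidene)hept-5-enoate
Product: 20 diethyl (2E,6E,9R,12Z)-12-[3-(furan-3-yl)propylidene]-6-methyl-2-(4-methylpent-3-en-1-yl)-9-(prop-1-en-2-yl)trideca-2,6-dienedioate
Conditions: 19 (1.5 equiv), toluene, 95 °C
Reagents that add atoms: none
Why: Wittig olefination with an α-alkyl ester-stabilised ylide, which places the ester trans to the aldehyde-derived chain (E, typically ≥ 95:5); the Z-enoate, furan and other alkenes are inert.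

Step 10
Reactants: 20 diethyl (2E,6E,9R,12Z)-12-[3-(furan-3-yl)propylidene]-6-methyl-2-(4-methylpent-3-en-1-yl)-9-(prop-1-en-2-yl)trideca-2,6-dienedioate
Product: 21 (2E,6E,9R,12Z)-12-[3-(furan-3-yl)propylidene]-6-methyl-2-(4-methylpent-3-en-1-yl)-9-(prop-1-en-2-yl)trideca-2,6-dienedioic acid (CNP0235727.2)
Conditions: LiOH·H2O (10 equiv), THF/MeOH/H2O 3:1:1, 45 °C; then 1 M HCl to pH 3, 0 °C
Reagents that add atoms: lithium hydroxide, [Li+].[OH-]
Why: saponification by acyl–oxygen cleavage of both ethyl esters under conditions too mild to isomerise the α-alkyl enoates or to harm the furan and the stereocentre.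

**Compound list**
1 | (R)-(+)-limonene, (4R)-1-methyl-4-(prop-1-en-2-yl)cyclohex-1-ene | CC1=CC[C@@H](CC1)C(C)=C | starting material
2 | (3R)-6-hydroperoxy-6-methoxy-3-(prop-1-en-2-yl)heptanal (C6 epimers) | O=CC[C@@H](CCC(C)(OC)OO)C(C)=C | intermediate
3 | (5R)-2-methoxy-7-oxo-5-(prop-1-en-2-yl)heptan-2-yl ethaneperoxoate (C2 epimers) | O=CC[C@@H](CCC(C)(OC)OOC(C)=O)C(C)=C | intermediate
4 | (3R)-5-oxo-3-(prop-1-en-2-yl)pentyl acetate | O=CC[C@@H](CCOC(C)=O)C(C)=C | intermediate
5 | (3R,5RS)-5-hydroxy-6-methyl-3-(prop-1-en-2-yl)hept-6-en-1-yl acetate | C=C(C)C(O)C[C@@H](CCOC(C)=O)C(C)=C | intermediate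
6 | (3RS,5R)-2-methyl-5-(prop-1-en-2-yl)hept-1-ene-3,7-diol | C=C(C)C(O)C[C@@H](CCO)C(C)=C | intermediate
7 | (3RS,5S)-7-iodo-2-methyl-5-(prop-1-en-2-yl)hept-1-en-3-ol | C=C(C)C(O)C[C@@H](CCI)C(C)=C | intermediate
8 | ethyl 2-[bis(2-methylphenoxy)phosphoryl]acetate | CCOC(=O)CP(=O)(Oc1ccccc1C)Oc1ccccc1C | starting material
9 | ethyl (2RS,5R,7RS)-2-[bis(2-methylphenoxy)phosphoryl]-7-hydroxy-8-methyl-5-(prop-1-en-2-yl)non-8-enoate | C=C(C)C(O)C[C@@H](CCC(C(=O)OCC)P(=O)(Oc1ccccc1C)Oc1ccccc1C)C(C)=C | intermediate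
10 | 3-bromofuran | Brc1ccoc1 | starting material
11 | prop-2-en-1-ol (allyl alcohol) | C=CCO | starting material
12 | 3-(furan-3-yl)propanal | O=CCCc1ccoc1 | intermediate
13 | ethyl (2Z,5R,7RS)-2-[3-(furan-3-yl)propylidene]-7-hydroxy-8-methyl-5-(prop-1-en-2-yl)non-8-enoate | C=C(C)C(O)C[C@@H](CC/C(=C/CCc1ccoc1)C(=O)OCC)C(C)=C | intermediate
14 | ethyl (2Z,5R,7RS)-7-(ethenyloxy)-2-[3-(furan-3-yl)propylidene]-8-methyl-5-(prop-1-en-2-yl)non-8-enoate | C=COC(C(C)=C)C[C@@H](CC/C(=C/CCc1ccoc1)C(=O)OCC)C(C)=C | intermediate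
15 | ethyl (2Z,5R,7E)-2-[3-(furan-3-yl)propylidene]-8-methyl-11-oxo-5-(prop-1-en-2-yl)undec-7-enoate | O=CCC/C(C)=C/C[C@@H](CC/C(=C/CCc1ccoc1)C(=O)OCC)C(C)=C | intermediate
16 | ethyl 2-(triphenyl-λ5-phosphanylidene)acetate | CCOC(=O)C=P(c1ccccc1)(c1ccccc1)c1ccccc1 | starting material
17 | 5-bromo-2-methylpent-2-ene | CC(C)=CCCBr | starting material
18 | (1-ethoxy-6-methyl-1-oxohept-5-en-2-yl)triphenylphosphonium bromide | CCOC(=O)C(CCC=C(C)C)[P+](c1ccccc1)(c1ccccc1)c1ccccc1.[Br-] | intermediate
19 | ethyl 6-methyl-2-(triphenyl-λ5-phosphanylidene)hept-5-enoate | CCOC(=O)C(CCC=C(C)C)=P(c1ccccc1)(c1ccccc1)c1ccccc1 | intermediate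
20 | diethyl (2E,6E,9R,12Z)-12-[3-(furan-3-yl)propylidene]-6-methyl-2-(4-methylpent-3-en-1-yl)-9-(prop-1-en-2-yl)trideca-2,6-dienedioate | C=C(C)[C@@H](C/C=C(\C)CC/C=C(\CCC=C(C)C)C(=O)OCC)CC/C(=C/CCc1ccoc1)C(=O)OCC | intermediate
21 | (2E,6E,9R,12Z)-12-[3-(furan-3-yl)propylidene]-6-methyl-2-(4-methylpent-3-en-1-yl)-9-(prop-1-en-2-yl)trideca-2,6-dienedioic acid | C=C(C)[C@@H](C/C=C(\C)CC/C=C(\CCC=C(C)C)C(=O)O)CC/C(=C/CCc1ccoc1)C(=O)O | target
22 | 5,6-dihydro-2H-pyran-2-one (bought only for the fallback to step 1) | O=C1C=CCCO1 | starting material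
23 | 4,4,5,5-tetramethyl-2-(prop-1-en-2-yl)-1,3,2-dioxaborolane (bought only for the fallback to step 1) | CC(=C)B1OC(C)(C)C(C)(C)O1 | starting material

**Step count**
Total steps: 10. Longest linear sequence: 8 (steps 1, 2, 3, 4, 6, 7, 9, 10, from limonene).

**Steps most likely to fail, and fallbacks**

Step 1 (the proposed new step). Ozone may also attack the isopropenyl group, and part of the primary ozonide may open the other way, which would give methyl (3R)-6-oxo-3-(prop-1-en-2-yl)heptanoate instead of 4. Whether this sequence has been run on a 1-methylcycloalkene before is not certain; the opening ratio is an estimate from the usual preference for the more substituted carbonyl oxide.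
Fallback (known chemistry): it sets out from 22 and 23 in place of 1 and comes back at 6. Rh(acac)(C2H4)2 (3 mol%) and (R)-BINAP in dioxane/H2O 10:1 at 100 °C transfer the isopropenyl group of 23 to 22 (Hayashi–Miyaura conjugate addition). (R)-BINAP is the ligand hand expected to give the R product on this lactone by analogy with aryl additions. The product is (4R)-4-(prop-1-en-2-yl)oxan-2-one F1. i-Bu2AlH (CH2Cl2, −78 °C) reduces it to the lactol (4R)-4-(prop-1-en-2-yl)oxan-2-ol F2. Isopropenylmagnesium bromide (2.5 equiv, THF, 0 °C) opens F2 through its hydroxy aldehyde form to 6. This costs one more linear step.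

Step 3. The secondary allylic alcohol may compete for the reagent, or the 1,5-diol may close to an oxane on the phosphonium intermediate.
Fallback: it sets out from 6 and comes back at 9, with no phosphorus activation and no iodide. 2,4,6-Tri(propan-2-yl)benzenesulfonyl chloride (1.1 equiv, Et3N, DMAP, CH2Cl2, 0 °C) sulfonylates only the primary hydroxyl by steric control and gives (3R,5RS)-5-hydroxy-6-methyl-3-(prop-1-en-2-yl)hept-6-en-1-yl 2,4,6-tri(propan-2-yl)benzenesulfonate F3. F3 alkylates the sodium salt of 8 (NaH, DMF, 50 °C) to give 9 directly.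

Step 8. The unactivated homoallylic bromide may alkylate the stabilised ylide too slowly.
Fallback: it sets out from 15, 16 and 17 and comes back at 20, moving the C–C bond to a cross-coupling. 16 is brominated with N-bromosuccinimide (CH2Cl2, −20 °C) to ethyl 2-bromo-2-(triphenyl-λ5-phosphanylidene)acetate F4. F4 olefinates 15 in the same flask to diethyl (2Z,6E,9R,12Z)-2-bromo-12-[3-(furan-3-yl)propylidene]-6-methyl-9-(prop-1-en-2-yl)trideca-2,6-dienedioate F5, with bromine cis to the chain. 17 and zinc dust (LiCl, THF, 40 °C) give bromo(4-methylpent-3-en-1-yl)zinc F6. Negishi coupling of F5 with F6 (Pd(PPh3)4, THF, 50 °C) replaces bromine with retention and gives 20.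

Further compounds
F1 | step 1 | (4R)-4-(prop-1-en-2-yl)oxan-2-one | O=C1C[C@@H](CCO1)C(C)=C
F2 | step 1 | (4R)-4-(prop-1-en-2-yl)oxan-2-ol (both anomers) | OC1C[C@@H](CCO1)C(C)=C
F3 | step 3 | (3R,5RS)-5-hydroxy-6-methyl-3-(prop-1-en-2-yl)hept-6-en-1-yl 2,4,6-tri(propan-2-yl)benzenesulfonate | C=C(C)C(O)C[C@@H](CCOS(=O)(=O)c1c(C(C)C)cc(C(C)C)cc1C(C)C)C(C)=C
F4 | step 8 | ethyl 2-bromo-2-(triphenyl-λ5-phosphanylidene)acetate | CCOC(=O)C(Br)=P(c1ccccc1)(c1ccccc1)c1ccccc1
F5 | step 8 | diethyl (2Z,6E,9R,12Z)-2-bromo-12-[3-(furan-3-yl)propylidene]-6-methyl-9-(prop-1-en-2-yl)trideca-2,6-dienedioate | C=C(C)[C@@H](C/C=C(\C)CC/C=C(\Br)C(=O)OCC)CC/C(=C/CCc1ccoc1)C(=O)OCC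
F6 | step 8 | bromo(4-methylpent-3-en-1-yl)zinc | CC(C)=CCC[Zn]Br
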